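**Retrosynthetic overview**
1. The C6 ester is cut last: Yamaguchi acylation of hydroxy lactone 26 with epoxy acid 29, made by Sharpless epoxidation of tiglyl alcohol and oxidation.
2. Key disconnection: the C7–C8 bond, which is shared by the ten-membered carbocycle (C1–C10) and the γ-lactone (C7, C8, O, C12, C11). One ring-closing allylboration/lactonisation of aldehyde–allylboronate 23 closes both rings and sets C7 and C8 from C6.
3. Enabling feature: C7 carries C11 of the α-methylene lactone (C11=C13H2, C12=O), so C7 is the γ-carbon of a 2-(methoxycarbonyl)allylboronate and C8 a carbonyl carbon. The (Z)-C4=C5 alkene and the flat furanone ring (O, C10, C1, C2, C3) hold C9 and C6 on one side.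
4. The allylboronate geometry comes from ynoate 18 (syn-hydrostannation, iodination, Negishi coupling). C6 is set by catalytic alkynylation of (Z)-enal 14. The furanone comes from 5-endo-dig closure of an α′-hydroxy ynone, built from the acetylide of (Z)-3-methylpent-2-en-4-yn-1-ol and a lactone from (R)-citramalic acid (C10 bought).
5. Ring order: furanone (step 6), then ten-membered carbocycle and γ-lactone together (step 14); the side-chain oxirane is made separately (step 16).

Key step: step 14

Remark on locants (germacrane numbering): C1 furanone C=O, C2 furanone CH, C3 furanone O–C=, C4 (CH3)=C5, C6 (ester oxygen), C7, C8 (lactone oxygen), C9 (CH2), C10 (quaternary: CH3 and furanone oxygen), C11 (=C13H2), C12 lactone C=O. The target is 6R,7R,8S,10R and carries a (2S,3R)-2,3-dimethyloxirane-2-carboxylate (methyl groups cis).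

Assumption: (S,S)-ProPhenol is taken as the ligand enantiomer that gives the 6R carbinol in step 9; if a test on a simple (Z)-enal shows the opposite sense, the (R,R)-ligand is used and nothing else changes.

**Route**

Step 1
Reactants: 1 (R)-citramalic acid
Product: 2 2-[(4R)-2,2,4-trimethyl-5-oxo-1,3-dioxolan-4-yl]acetic acid
Conditions: 2,2-dimethoxypropane, p-TsOH·H2O (cat.), acetone, rt
Reagents that add atoms: 2,2-dimethoxypropane, COC(C)(C)OC
Why: Acid-catalysed acetonide (dioxolanone) formation ties the tertiary hydroxyl to the adjacent carboxyl in a five-membered ring and leaves the CH2CO2H arm free, while the purchased quaternary centre (later C10) is not touched.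

Step 2
Reactants: 2 dioxolanone acid
Product: 4 (3R)-3-hydroxy-3-methyloxolan-2-one, via hydroxyethyl dioxolanone 3 (not isolated)
Conditions: BH3·SMe2, THF, 0 °C to rt; MeOH quench; then p-TsOH·H2O (cat.), CH2Cl2, rt
Reagents that add atoms: none
Why: Chemoselective borane reduction of the free carboxylic acid beside the dioxolanone, followed by acid-catalysed translactonisation of the new primary alcohol onto the activated carbonyl with loss of acetone, should give the five-membered lactone.

Step 3
Reactants: 4 hydroxy lactone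
Product: 5 (3R)-3-methyl-3-[(trimethylsilyl)oxy]oxolan-2-one
Conditions: TMSCl, imidazole, CH2Cl2, 0 °C to rt
Reagents that add atoms: chlorotrimethylsilane, C[Si](C)(C)Cl
Why: Silyl ether formation masks the tertiary hydroxyl so that one equivalent of acetylide suffices in step 5, and the group is lost again in the methanolysis of step 6.

Step 4
Reactants: 6 (2Z)-3-methylpent-2-en-4-yn-1-ol
Product: 7 tert-butyldimethylsilyl ether of 6
Conditions: TBSCl, imidazole, CH2Cl2, 0 °C to rt
Reagents that add atoms: tert-butylchlorodimethylsilane, CC(C)(C)[Si](C)(C)Cl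
Why: Silyl protection keeps the (Z)-allylic oxygen from adding 5-exo to the ynone made in step 5, and the Z geometry of the later C4=C5 alkene is bought with the starting material.

Step 5
Reactants: 7 silyl enyne; 5 silyloxy lactone
Product: 9 (3R,7Z)-9-[(tert-butyldimethylsilyl)oxy]-1-hydroxy-3,7-dimethyl-3-[(trimethylsilyl)oxy]non-7-en-5-yn-4-one (in equilibrium with its five-membered lactol), via lithium acetylide 8 (not isolated)
Conditions: n-BuLi (1.0 equiv), THF, −78 °C; then 5, −78 °C; AcOH quench at −78 °C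
Reagents that add atoms: none
Why: Addition of a lithium acetylide to a lactone should stop at the ketone oxidation level because the tetrahedral lithium lactolate persists at −78 °C, and the lactone has no α-hydrogen to enolise.

Step 6
Reactants: 9 hydroxy ynone
Product: 12 (2R)-5-[(2Z)-4-hydroxybut-2-en-2-yl]-2-(2-hydroxyethyl)-2-methylfuran-3(2H)-one, via hydroxy ynone 10 (not isolated), via furanone silyl ether 11 (not isolated)
Conditions: K2CO3 (0.2 equiv), MeOH, 0 °C to rt; then CSA (0.5 equiv), 0 °C
Reagents that add atoms: none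
Why: Methanolysis of the TMS ether frees the tertiary alkoxide, which closes the 3(2H)-furanone by 5-endo-dig oxa-Michael addition to the ynone (any β-methoxy enone from methanol addition converges on the same furanone once acid is added), and the acid then cleaves the primary allylic TBS ether.

Step 7
Reactants: 12 furanone diol
Product: 13 (2Z)-3-[(5R)-5-(2-hydroxyethyl)-5-methyl-4-oxo-4,5-dihydrofuran-2-yl]but-2-enal
Conditions: MnO2 (activated, 15 equiv), CH2Cl2, rt, dark
Reagents that add atoms: none
Why: Manganese dioxide oxidation is selective for the allylic alcohol over the saturated primary alcohol, and the neutral conditions in the dark should keep the Z alkene.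

Step 8
Reactants: 13 hydroxy enal
Product: 14 triethylsilyl ether of 13
Conditions: TESCl, imidazole, CH2Cl2, 0 °C
Reagents that add atoms: chlorotriethylsilane, CC[Si](Cl)(CC)CC
Why: Silylation of the only hydroxyl gives a labile primary TES ether that can later be removed beside a secondary TBS ether.

Step 9
Reactants: 14 enal; 15 methyl propiolate
Product: 17 methyl (4R,5Z)-4-hydroxy-6-{(5R)-5-methyl-4-oxo-5-[2-(triethylsilyloxy)ethyl]-4,5-dihydrofuran-2-yl}hept-5-en-2-ynoate, via methylzinc alkynylide 16 (not isolated)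
Conditions: Me2Zn (3 equiv), (S,S)-ProPhenol [2,6-bis{[(2S)-2-(hydroxydiphenylmethyl)pyrrolidin-1-yl]methyl}-4-methylphenol] (20 mol%), Ph3PO (40 mol%), toluene, 4 °C; aq. NH4Cl
Reagents that add atoms: none
Why: Catalytic asymmetric alkynylation of an enal by a zinc alkynylide held in the dinuclear zinc–ProPhenol complex should set C6 (R) by ligand control of the aldehyde face, the remote C10 centre having no influence.

Step 10
Reactants: 17 propargylic alcohol
Product: 18 methyl (4R,5Z)-4-[(tert-butyldimethylsilyl)oxy]-6-{(5R)-5-methyl-4-oxo-5-[2-(triethylsilyloxy)ethyl]-4,5-dihydrofuran-2-yl}hept-5-en-2-ynoate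
Conditions: TBSOTf, 2,6-lutidine, CH2Cl2, −78 °C
Reagents that add atoms: tert-butyldimethylsilyl triflate, CC(C)(C)[Si](C)(C)OS(=O)(=O)C(F)(F)F
Why: Low-temperature silylation with a hindered base avoids amine-induced isomerisation of the γ-hydroxy ynoate, and C6 has to stay capped because its free hydroxyl would later close a butenolide on C12.

Step 11
Reactants: 18 ynoate
Product: 20 methyl (2E,4R,5Z)-4-[(tert-butyldimethylsilyl)oxy]-2-iodo-6-{(5R)-5-methyl-4-oxo-5-[2-(triethylsilyloxy)ethyl]-4,5-dihydrofuran-2-yl}hepta-2,5-dienoate, via vinylstannane 19 (not isolated)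
Conditions: Bu3SnH (1.2 equiv), Pd(PPh3)4 (3 mol%), THF, 0 °C; then I2 (1.1 equiv), CH2Cl2, 0 °C, dark
Reagents that add atoms: iodine, II
Why: Palladium-catalysed hydrostannation of an ynoate is a syn addition that puts tin on the carbon next to the ester (C11) and hydrogen on C7, and iododestannylation proceeds with retention, so C6 ends cis to CO2Me.

Step 12
Reactants: 20 vinyl iodide
Product: 21 methyl (2Z,4R,5Z)-4-[(tert-butyldimethylsilyl)oxy]-6-{(5R)-5-methyl-4-oxo-5-[2-(triethylsilyloxy)ethyl]-4,5-dihydrofuran-2-yl}-2-[(4,4,5,5-tetramethyl-1,3,2-dioxaborolan-2-yl)methyl]hepta-2,5-dienoate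
Conditions: ICH2Bpin (2.5 equiv), Zn dust (activated), THF, rt; then 20, Pd(PPh3)4 (5 mol%), THF, rt to 40 °C
Reagents that add atoms: 2-(iodomethyl)-4,4,5,5-tetramethyl-1,3,2-dioxaborolane, ICB1OC(C)(C)C(C)(C)O1
Why: Negishi coupling of an alkenyl iodide with a (boryl)methylzinc iodide keeps the alkene geometry and should deliver the 2-(methoxycarbonyl)allylboronate with CH2B trans to C6.

Step 13
Reactants: 21 allylboronate
Product: 22 primary alcohol of 21 (C8–OH free, C6–OTBS kept)
Conditions: PPTS (0.2 equiv), MeOH/CH2Cl2 (1:1), 0 °C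
Reagents that add atoms: none
Why: Acid-catalysed methanolysis removes a primary TES ether much faster than a secondary TBS ether, and the ester-bearing pinacol allylboronate is inert to it.

Step 14
Reactants: 22 hydroxy allylboronate
Product: 25 (6R,7R,8S,10R)-6-O-TBS tricyclic lactone (target core with OTBS at C6), via aldehyde 23 (not isolated), via borate ester 24 (not isolated)
Conditions: DMP (1.3 equiv), CH2Cl2, 0 °C to rt; filtration through Celite; dilution to 0.001 M in toluene/CH2Cl2, Sc(OTf)3 (0.5 equiv), 4 Å MS, −20 °C to rt; then CSA (0.5 equiv), rt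
Reagents that add atoms: none
Why: Proposed new method: a ring-closing allylboration to a ten-membered carbocycle is not known, the closest known reactions being the Sc(OTf)3-catalysed intermolecular allylboration/lactonisation of aldehydes with 2-alkoxycarbonyl allylboronates, intramolecular allylborations that close five- to eight-membered rings and CrCl2-mediated intramolecular allylations that close ten-membered germacranolide rings. Dess–Martin oxidation unmasks the C8 aldehyde 23, Sc(OTf)3 binds a pinacolate oxygen and makes boron more Lewis acidic, and C7 (the γ-carbon of the allylboronate) adds to the C8 carbonyl through a closed six-membered chair transition state (Zimmerman–Traxler, type 1 allylation) with allylic transposition, which forms the C7–C8 bond, the C11=C13 exo-methylene and borate 24 in one event; CSA then exchanges borate and methyl ester for the lactone. The carbocycle closes by 10-exo-trig addition to the aldehyde (nine ring atoms if counted through the furanone oxygen) and the lactone by 5-exo-trig acyl substitution of O8 at C12. C8 (S) follows from the chair: the fixed alkene geometry (C6 trans to CH2B) places C6 equatorial next to the equatorial aldehyde chain C9, which gives the anti adduct and therefore the trans-fused lactone. C7 (R) follows from C6: allylic 1,3-strain against the cis CO2Me keeps H6 in the alkene plane, so the aldehyde, tethered through C5, reaches C7 on the face opposite the OTBS group. The step needs cyclisation to beat oligomerisation and β-elimination of the furanone oxygen from the aldehyde, which high dilution, the turn imposed by the (Z)-C4=C5 alkene and the flat furanone, and the base-free medium should secure.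

Step 15
Reactants: 25 silyl lactone
Product: 26 (6R,7S,8S,10R)-6-hydroxy tricyclic lactone
Conditions: HF·pyridine, pyridine, THF, 0 °C to rt
Reagents that add atoms: none
Why: Fluoride-induced desilylation under buffered, non-basic conditions should free the C6 hydroxyl without translactonisation from O8 to O6, and no stereocentre is touched.

Step 16
Reactants: 27 (2E)-2-methylbut-2-en-1-ol (tiglyl alcohol)
Product: 28 [(2R,3R)-2,3-dimethyloxiran-2-yl]methanol
Conditions: Ti(OiPr)4 (10 mol%), D-(−)-diethyl tartrate (12 mol%), t-BuOOH (anhydrous, isooctane), 4 Å MS, CH2Cl2, −20 °C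
Reagents that add atoms: tert-butyl hydroperoxide, CC(C)(C)OO
Why: Sharpless asymmetric epoxidation delivers oxygen to one face of the allylic alcohol under control of the tartrate–titanium complex and sets both oxirane centres (2R,3R), the cis relation of the two methyl groups coming from the E alkene.

Step 17
Reactants: 28 epoxy alcohol
Product: 29 (2S,3R)-2,3-dimethyloxirane-2-carboxylic acid
Conditions: RuCl3·xH2O (2 mol%), NaIO4 (3 equiv), MeCN/EtOAc/H2O, 0 °C to rt
Reagents that add atoms: water, O
Why: Ruthenium tetroxide oxidation (RuO4 formed catalytically from RuCl3 and NaIO4) takes the primary alcohol to the acid through the aldehyde hydrate without touching the oxirane centres, whose descriptors change to 2S,3R only through the priority rules.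

Step 18
Reactants: 26 hydroxy lactone; 29 epoxy acid
Product: 31 target CNP0258430.2, via mixed anhydride 30 (not isolated)
Conditions: 29 (2 equiv), 2,4,6-trichlorobenzoyl chloride, Et3N, toluene, rt; then 26, DMAP, toluene, rt
Reagents that add atoms: none
Why: Yamaguchi esterification should acylate the hindered C6 hydroxyl because DMAP opens the mixed anhydride at the oxirane carbonyl, the other carbonyl being shielded by two ortho chlorines, and C6 keeps its configuration since its C–O bond is not broken.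

**Compound list**
1 | (R)-citramalic acid, (2R)-2-hydroxy-2-methylbutanedioic acid | C[C@@](O)(CC(=O)O)C(=O)O | starting material
2 | 2-[(4R)-2,2,4-trimethyl-5-oxo-1,3-dioxolan-4-yl]acetic acid | C[C@]1(CC(=O)O)OC(C)(C)OC1=O | intermediate
3 | (5R)-5-(2-hydroxyethyl)-2,2,5-trimethyl-1,3-dioxolan-4-one | C[C@]1(CCO)OC(C)(C)OC1=O | intermediate
4 | (3R)-3-hydroxy-3-methyloxolan-2-one | C[C@@]1(O)CCOC1=O | intermediate
5 | (3R)-3-methyl-3-[(trimethylsilyl)oxy]oxolan-2-one | C[C@@]1(O[Si](C)(C)C)CCOC1=O | intermediate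
6 | (2Z)-3-methylpent-2-en-4-yn-1-ol | C#C/C(C)=C\CO | starting material
7 | tert-butyldimethyl{[(2Z)-3-methylpent-2-en-4-yn-1-yl]oxy}silane | C#C/C(C)=C\CO[Si](C)(C)C(C)(C)C | intermediate
8 | lithium acetylide of 7 | [Li]C#C/C(C)=C\CO[Si](C)(C)C(C)(C)C | intermediate
9 | (3R,7Z)-9-[(tert-butyldimethylsilyl)oxy]-1-hydroxy-3,7-dimethyl-3-[(trimethylsilyl)oxy]non-7-en-5-yn-4-one | C[C@@](O[Si](C)(C)C)(CCO)C(=O)C#C/C(C)=C\CO[Si](C)(C)C(C)(C)C | intermediate
10 | (3R,7Z)-9-[(tert-butyldimethylsilyl)oxy]-1,3-dihydroxy-3,7-dimethylnon-7-en-5-yn-4-one | C[C@@](O)(CCO)C(=O)C#C/C(C)=C\CO[Si](C)(C)C(C)(C)C | intermediate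
11 | (2R)-5-{(2Z)-4-[(tert-butyldimethylsilyl)oxy]but-2-en-2-yl}-2-(2-hydroxyethyl)-2-methylfuran-3(2H)-one | C[C@]1(CCO)OC(=CC1=O)/C(C)=C\CO[Si](C)(C)C(C)(C)C | intermediate
12 | (2R)-5-[(2Z)-4-hydroxybut-2-en-2-yl]-2-(2-hydroxyethyl)-2-methylfuran-3(2H)-one | C[C@]1(CCO)OC(=CC1=O)/C(C)=C\CO | intermediate
13 | (2Z)-3-[(5R)-5-(2-hydroxyethyl)-5-methyl-4-oxo-4,5-dihydrofuran-2-yl]but-2-enal | C[C@]1(CCO)OC(=CC1=O)/C(C)=C\C=O | intermediate
14 | (2Z)-3-{(5R)-5-methyl-4-oxo-5-[2-(triethylsilyloxy)ethyl]-4,5-dihydrofuran-2-yl}but-2-enal | C[C@]1(CCO[Si](CC)(CC)CC)OC(=CC1=O)/C(C)=C\C=O | intermediate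
15 | methyl propiolate | C#CC(=O)OC | starting material
16 | methyl 3-(methylzincio)prop-2-ynoate | C[Zn]C#CC(=O)OC | intermediate
17 | methyl (4R,5Z)-4-hydroxy-6-{(5R)-5-methyl-4-oxo-5-[2-(triethylsilyloxy)ethyl]-4,5-dihydrofuran-2-yl}hept-5-en-2-ynoate | C[C@]1(CCO[Si](CC)(CC)CC)OC(=CC1=O)/C(C)=C\[C@@H](O)C#CC(=O)OC | intermediate
18 | 4-O-tert-butyldimethylsilyl ether of 17 | C[C@]1(CCO[Si](CC)(CC)CC)OC(=CC1=O)/C(C)=C\[C@@H](O[Si](C)(C)C(C)(C)C)C#CC(=O)OC | intermediate
19 | methyl (2E,4R,5Z)-4-(TBSO)-6-(furanonyl)-2-(tributylstannyl)hepta-2,5-dienoate (Sn trans to C6) | C[C@]1(CCO[Si](CC)(CC)CC)OC(=CC1=O)/C(C)=C\[C@@H](O[Si](C)(C)C(C)(C)C)/C=C(/[Sn](CCCC)(CCCC)CCCC)C(=O)OC | intermediate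
20 | methyl (2E,4R,5Z)-4-(TBSO)-2-iodo-6-(furanonyl)hepta-2,5-dienoate (I trans to C6, CO2Me cis) | C[C@]1(CCO[Si](CC)(CC)CC)OC(=CC1=O)/C(C)=C\[C@@H](O[Si](C)(C)C(C)(C)C)/C=C(/I)C(=O)OC | intermediate
21 | methyl (2Z,4R,5Z)-4-(TBSO)-6-(furanonyl)-2-[(pinacolatoboryl)methyl]hepta-2,5-dienoate (CH2B trans to C6), C8–OTES | C[C@]1(CCO[Si](CC)(CC)CC)OC(=CC1=O)/C(C)=C\[C@@H](O[Si](C)(C)C(C)(C)C)/C=C(/CB2OC(C)(C)C(C)(C)O2)C(=O)OC | intermediate
22 | primary alcohol of 21 (C8–OH) | C[C@]1(CCO)OC(=CC1=O)/C(C)=C\[C@@H](O[Si](C)(C)C(C)(C)C)/C=C(/CB2OC(C)(C)C(C)(C)O2)C(=O)OC | intermediate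
23 | C8 aldehyde of 22 | C[C@]1(CC=O)OC(=CC1=O)/C(C)=C\[C@@H](O[Si](C)(C)C(C)(C)C)/C=C(/CB2OC(C)(C)C(C)(C)O2)C(=O)OC | intermediate
24 | ring-closed borate: ten-membered carbocycle, C8–O–Bpin, C7 bearing 1-(methoxycarbonyl)vinyl, C6–OTBS (6R,7R,8S,10R) | C=C(C(=O)OC)[C@@H]1[C@@H](OB2OC(C)(C)C(C)(C)O2)C[C@@]3(C)OC(=CC3=O)/C(C)=C\[C@H]1O[Si](C)(C)C(C)(C)C | intermediate
25 | (6R,7R,8S,10R)-6-O-TBS tricyclic lactone | C=C1C(=O)O[C@H]2C[C@@]3(C)OC(=CC3=O)/C(C)=C\[C@@H](O[Si](C)(C)C(C)(C)C)[C@H]12 | intermediate
26 | (6R,7S,8S,10R)-6-hydroxy tricyclic lactone | C=C1C(=O)O[C@H]2C[C@@]3(C)OC(=CC3=O)/C(C)=C\[C@@H](O)[C@H]12 | intermediate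
27 | (2E)-2-methylbut-2-en-1-ol | C/C=C(\C)CO | starting material
28 | [(2R,3R)-2,3-dimethyloxiran-2-yl]methanol | OC[C@@]1(C)O[C@@H]1C | intermediate
29 | (2S,3R)-2,3-dimethyloxirane-2-carboxylic acid | O=C(O)[C@@]1(C)O[C@@H]1C | intermediate
30 | (2S,3R)-2,3-dimethyloxirane-2-carboxylic 2,4,6-trichlorobenzoic anhydride | O=C(OC(=O)c1c(Cl)cc(Cl)cc1Cl)[C@@]1(C)O[C@@H]1C | intermediate
31 | CNP0258430.2 | C=C1C(=O)O[C@H]2C[C@@]3(C)OC(=CC3=O)/C(C)=C\[C@@H](OC(=O)[C@@]3(C)O[C@@H]3C)[C@H]12 | target

**Step count and risks**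
Total step count: 18. Longest linear sequence: 15 steps (steps 1–3, 5–15 and 18).

Steps most likely to fail:

1. Step 14 (key step, proposed new method). Oligomerisation may outrun ring closure, the aldehyde may reach the wrong face of C7, or β-elimination may open the furanone before the C–C bond forms. The fallback uses the known CrCl2-mediated intramolecular allylation. It sets out from iodide 20: Stille coupling with Bu3SnCH2OH (Pd(PPh3)4, dioxane, 80 °C) should give allylic alcohol F1; CBr4/PPh3 should give allylic bromide F2; PPTS/MeOH should give primary alcohol F3; DMP should give bromo aldehyde F4. CrCl2 (excess, THF, 0.002 M, rt) should convert F4 into allylchromium species F5, which closes the ten-membered ring in a Nozaki–Hiyama–Kishi-type allylation to hydroxy ester F6 after work-up. CSA lactonises F6, and the route is rejoined at 25.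

2. Step 9. Face selectivity may erode with the hindered β,β-disubstituted (Z)-enal, and the enal may isomerise from Z to E under the zinc alkoxide conditions. The fallback sets out from enal 14: deprotonation of 15 with LiHMDS (THF, −78 °C) gives lithium propiolate F7, which adds to 14 to give the C6-epimeric alcohols F8. MnO2 should oxidise them to ynone F9, and reagent-controlled Midland reduction with (R)-Alpine-Borane (THF, rt), in which the alkyne plays the small group, should return to the route at 17.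

3. Step 18. Acylation of the hindered C6 hydroxyl by the α-quaternary acid may be slow, and base-induced translactonisation from O8 to O6 may compete. The fallback moves the acylation before the lactone exists. It sets out from 17 and acid 29: Yamaguchi esterification (via 30) at the unhindered propargylic hydroxyl should give epoxy ester F10. Hydrostannation as in step 11 gives stannane F11 and iodination gives iodide F12; Negishi coupling as in step 12 gives allylboronate F13; PPTS/MeOH gives alcohol F14. DMP gives aldehyde F15, and Sc(OTf)3 then CSA close the carbocycle (borate F16) and the lactone, arriving directly at 31.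

**Further compounds**
F1 | step 14 | allylic alcohol: 20 with CH2OH in place of iodine | C[C@]1(CCO[Si](CC)(CC)CC)OC(=CC1=O)/C(C)=C\[C@@H](O[Si](C)(C)C(C)(C)C)/C=C(/CO)C(=O)OC
F2 | step 14 | allylic bromide from F1 | C[C@]1(CCO[Si](CC)(CC)CC)OC(=CC1=O)/C(C)=C\[C@@H](O[Si](C)(C)C(C)(C)C)/C=C(/CBr)C(=O)OC
F3 | step 14 | primary alcohol of F2 (C8–OH) | C[C@]1(CCO)OC(=CC1=O)/C(C)=C\[C@@H](O[Si](C)(C)C(C)(C)C)/C=C(/CBr)C(=O)OC
F4 | step 14 | bromo aldehyde from F3 | C[C@]1(CC=O)OC(=CC1=O)/C(C)=C\[C@@H](O[Si](C)(C)C(C)(C)C)/C=C(/CBr)C(=O)OC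
F5 | step 14 | allylchromium dichloride from F4 (C7=C11 geometry not fixed) | C[C@]1(CC=O)OC(=CC1=O)/C(C)=C\[C@@H](O[Si](C)(C)C(C)(C)C)C=C(C[Cr](Cl)Cl)C(=O)OC
F6 | step 14 | ring-closed hydroxy ester (C8–OH, C6–OTBS; 6R,7R,8S,10R) | C=C(C(=O)OC)[C@@H]1[C@@H](O)C[C@@]2(C)OC(=CC2=O)/C(C)=C\[C@H]1O[Si](C)(C)C(C)(C)C
F7 | step 9 | lithium salt of methyl propiolate | [Li]C#CC(=O)OC
F8 | step 9 | C6-epimeric mixture of 17 | C[C@]1(CCO[Si](CC)(CC)CC)OC(=CC1=O)/C(C)=C\C(O)C#CC(=O)OC
F9 | step 9 | ynone: C6 ketone of 17 | C[C@]1(CCO[Si](CC)(CC)CC)OC(=CC1=O)/C(C)=C\C(=O)C#CC(=O)OC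
F10 | step 18 | C6 (2S,3R)-epoxy ester of 17 | C[C@]1(CCO[Si](CC)(CC)CC)OC(=CC1=O)/C(C)=C\[C@@H](OC(=O)[C@@]2(C)O[C@@H]2C)C#CC(=O)OC
F11 | step 18 | vinylstannane from F10 (Sn trans to C6) | C[C@]1(CCO[Si](CC)(CC)CC)OC(=CC1=O)/C(C)=C\[C@@H](OC(=O)[C@@]2(C)O[C@@H]2C)/C=C(/[Sn](CCCC)(CCCC)CCCC)C(=O)OC
F12 | step 18 | vinyl iodide from F11 | C[C@]1(CCO[Si](CC)(CC)CC)OC(=CC1=O)/C(C)=C\[C@@H](OC(=O)[C@@]2(C)O[C@@H]2C)/C=C(/I)C(=O)OC
F13 | step 18 | allylboronate from F12 (C8–OTES) | C[C@]1(CCO[Si](CC)(CC)CC)OC(=CC1=O)/C(C)=C\[C@@H](OC(=O)[C@@]2(C)O[C@@H]2C)/C=C(/CB3OC(C)(C)C(C)(C)O3)C(=O)OC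
F14 | step 18 | primary alcohol of F13 | C[C@]1(CCO)OC(=CC1=O)/C(C)=C\[C@@H](OC(=O)[C@@]2(C)O[C@@H]2C)/C=C(/CB3OC(C)(C)C(C)(C)O3)C(=O)OC
F15 | step 18 | C8 aldehyde of F14 | C[C@]1(CC=O)OC(=CC1=O)/C(C)=C\[C@@H](OC(=O)[C@@]2(C)O[C@@H]2C)/C=C(/CB3OC(C)(C)C(C)(C)O3)C(=O)OC
F16 | step 18 | ring-closed borate with the C6 epoxy ester in place | C=C(C(=O)OC)[C@@H]1[C@@H](OB2OC(C)(C)C(C)(C)O2)C[C@@]3(C)OC(=CC3=O)/C(C)=C\[C@H]1OC(=O)[C@@]4(C)O[C@@H]4C
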